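The route rests on disconnecting the bond from C3 to the first carbon of the eleven-carbon side chain, together with the lactone bond O2–C1. C3 is a carbinol carbon between the benzylic C4 of the benzene ring and the unbranched chain, and its oxygen O2 lies a six-membered ring away from the ester carbon C1 on C8a. A ligand-controlled transfer of a functionalised alkyl group from zinc to an arylacetaldehyde therefore attaches the chain, sets 3R and, by 6-exo-trig acyl substitution, closes the lactone ring in one operation. The aldehyde bears an ortho methyl ester and both phenol oxygens as methyl ethers; the zinc reagent bears the terminal oxygen as a benzyl ether.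

Key step: step 8

Remark: positions follow isochroman-1-one numbering (C1 lactone carbonyl, O2, C3, C4, C4a, C5 to C8, C8a). C3 is R as read from the SMILES. The sense of induction assumed for the (1S,2S) ligand follows the usual model for this catalyst family and is to be confirmed on the first batch of adduct.

Step 1
Reactants: 1 1-bromo-3,5-dimethoxybenzene
Product: 3 2-bromo-4,6-dimethoxybenzaldehyde, via aryliminium chloride 2 (not isolated)
Conditions: POCl3, DMF, 0 °C → 90 °C; then ice-water, rt
Reagents that add atoms: N,N-dimethylformamide CN(C)C=O (formyl carbon); water O (carbonyl oxygen)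
Why: Vilsmeier–Haack formylation of this dimethoxyaryl bromide should go mainly ortho to bromine, a position para to one methoxy group and ortho to the other, and the minor isomer formylated between the two methoxy groups should be removable by crystallisation.

Step 2
Reactants: 3 2-bromo-4,6-dimethoxybenzaldehyde
Product: 4 2-bromo-4,6-dimethoxybenzoic acid
Conditions: NaClO2, NaH2PO4, 2-methyl-2-butene, t-BuOH/THF/H2O, 0 °C → rt
Reagents that add atoms: sodium chlorite NaClO2 [Na+].[O-]Cl=O
Why: Pinnick oxidation converts the aryl aldehyde into the acid under buffered conditions, and the excess alkene should trap hypochlorous acid before it can chlorinate the electron-rich ring.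

Step 3
Reactants: 4 2-bromo-4,6-dimethoxybenzoic acid
Product: 5 methyl 2-bromo-4,6-dimethoxybenzoate
Conditions: MeI, K2CO3, DMF, rt
Reagents that add atoms: iodomethane CI
Why: O-alkylation of the carboxylate (SN2 on iodomethane) avoids addition to the doubly ortho-substituted carbonyl carbon, which makes Fischer esterification of such acids slow.

Step 4
Reactants: 5 methyl 2-bromo-4,6-dimethoxybenzoate; 6 allylboronic acid pinacol ester (2-allyl-4,4,5,5-tetramethyl-1,3,2-dioxaborolane)
Product: 7 methyl 2,4-dimethoxy-6-(prop-2-en-1-yl)benzoate
Conditions: Pd(PPh3)4 (cat.), CsF, THF, reflux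
Reagents that add atoms: none
Why: Suzuki–Miyaura coupling of the aryl bromide, activated by its ortho ester, with the fluoride-activated allylboronate should give the allylarene, and the mild fluoride conditions should keep the alkene from moving into conjugation.

Step 5
Reactants: 7 methyl 2,4-dimethoxy-6-(prop-2-en-1-yl)benzoate
Product: 9 methyl 2,4-dimethoxy-6-(2-oxoethyl)benzoate, via ozonide 8 (not isolated)
Conditions: O3, CH2Cl2, −78 °C, Sudan Red 7B as end-point indicator; then PPh3, −78 °C → rt
Reagents that add atoms: ozone [O-][O+]=O
Why: Ozonolysis with reductive work-up should cleave the terminal alkene well before ozone attacks the arene, the dye marking the end point, and the arylacetaldehyde is taken into step 8 at once without storage.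

Step 6
Reactants: 10 undec-10-en-1-ol
Product: 11 benzyl undec-10-en-1-yl ether, i.e. [(undec-10-en-1-yloxy)methyl]benzene
Conditions: NaH, BnBr, Bu4NI (cat.), THF, 0 °C → rt
Reagents that add atoms: benzyl bromide BrCc1ccccc1
Why: Williamson ether synthesis on a primary alkoxide is reliable, and the benzyl ether tolerates the borane, Et2Zn and Ti(OiPr)4 of the later steps.

Step 7
Reactants: 11 benzyl undec-10-en-1-yl ether (2 equiv)
Product: 13 bis[11-(benzyloxy)undecyl]zinc, via alkyldiethylborane 12 (not isolated)
Conditions: Et2BH (1 equiv per alkene, from Et3B and BH3·SMe2), neat, 0 °C → rt, volatiles off; Et2Zn (neat, excess), 0 °C, then Et3B and excess Et2Zn off in vacuo (twice); residue taken up in toluene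
Reagents that add atoms: diethylzinc CC[Zn]CC
Why: Anti-Markovnikov hydroboration of the terminal alkene followed by boron–zinc exchange is the established entry to functionalised primary dialkylzincs; two molecules of 11 supply the two alkyl groups on one zinc atom (2 RBEt2 + Et2Zn → R2Zn + 2 Et3B), diethylzinc contributes only its zinc atom, and thorough evacuation of volatile Et3B and Et2Zn should drive the exchange and leave no ethyl groups on zinc.

Step 8
Reactants: 9 methyl 2,4-dimethoxy-6-(2-oxoethyl)benzoate; 13 bis[11-(benzyloxy)undecyl]zinc
Product: 15 (3R)-3-[11-(benzyloxy)undecyl]-6,8-dimethoxyisochroman-1-one, via hydroxy ester 14 (not isolated)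
Conditions: (1S,2S)-C6H10(NHSO2CF3)2 (8 mol%), Ti(OiPr)4 (2 equiv), toluene, −20 °C → 0 °C; then 1 M HCl; TsOH·H2O (cat.), toluene, rt
Reagents that add atoms: none
Why: The sulfonamide and Ti(OiPr)4 form a chiral titanium bis(sulfonamide) Lewis acid that activates the aldehyde of 9 while one undecyl group of 13 is handed over to the carbonyl carbon, which creates the bond from C3 to the first chain carbon and a C3 metal alkoxide; the second alkyl group on zinc is not transferred and is protonated on work-up. The closest known reaction type is the Ti(OiPr)4/bis(sulfonamide)-catalysed enantioselective addition of functionalised dialkylzincs to aliphatic aldehydes, applied here to an arylacetaldehyde. The lactone ring then closes by 6-exo-trig acyl substitution of the C3 oxygen on the ester carbon C1 with loss of methanol, either from the alkoxide on warming or from the free alcohol 14 under the acid of the work-up. The configuration at C3 is set by the ligand alone, the (1S,2S) antipode being expected to direct the alkyl group to the Re face (3R); as no other stereocentre is present, this can be checked on a sample of 14 (Mosher esters) or on 15 (chiral HPLC against the racemate) and the ligand enantiomer exchanged if the sense proves opposite. The step needs aldehyde-over-ester chemoselectivity and addition faster than enolisation of the benzylic α-CH2, and both should be secured by the low basicity and nucleophilicity of the dialkylzinc at −20 °C and by the two ortho substituents that shield the ester. Lactonisation breaks no bond at the C3 carbon, so the enantiomeric purity of 14 should pass unchanged into 15.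

Step 9
Reactants: 15 (3R)-3-[11-(benzyloxy)undecyl]-6,8-dimethoxyisochroman-1-one
Product: 17 (3R)-8-hydroxy-3-(11-hydroxyundecyl)-6-methoxyisochroman-1-one, via bis(dichloroboryl) ester 16 (not isolated)
Conditions: BCl3 (4 equiv, 1 M in CH2Cl2), C6HMe5 (3 equiv), CH2Cl2, −78 °C → 0 °C; then H2O
Reagents that add atoms: none
Why: Lewis-acid ether cleavage in which boron chelated between the lactone carbonyl and the peri C8 oxygen should remove that methyl group only, the same reagent should cleave the primary benzyl ether with pentamethylbenzene intercepting the benzyl cation, and the unchelated C6 methyl ether, the lactone and C3 should be untouched at 0 °C or below.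

Compound list
1 | 1-bromo-3,5-dimethoxybenzene | COc1cc(Br)cc(OC)c1 | starting material
2 | N-[(2-bromo-4,6-dimethoxyphenyl)methylidene]-N-methylmethanaminium chloride | C[N+](C)=Cc1c(Br)cc(OC)cc1OC.[Cl-] | intermediate
3 | 2-bromo-4,6-dimethoxybenzaldehyde | O=Cc1c(Br)cc(OC)cc1OC | intermediate
4 | 2-bromo-4,6-dimethoxybenzoic acid | OC(=O)c1c(Br)cc(OC)cc1OC | intermediate
5 | methyl 2-bromo-4,6-dimethoxybenzoate | COC(=O)c1c(Br)cc(OC)cc1OC | intermediate
6 | allylboronic acid pinacol ester | C=CCB1OC(C)(C)C(C)(C)O1 | starting material
7 | methyl 2,4-dimethoxy-6-(prop-2-en-1-yl)benzoate | COC(=O)c1c(OC)cc(OC)cc1CC=C | intermediate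
8 | methyl 2,4-dimethoxy-6-[(1,2,4-trioxolan-3-yl)methyl]benzoate | COC(=O)c1c(OC)cc(OC)cc1CC1OCOO1 | intermediate
9 | methyl 2,4-dimethoxy-6-(2-oxoethyl)benzoate | COC(=O)c1c(OC)cc(OC)cc1CC=O | intermediate
10 | undec-10-en-1-ol | C=CCCCCCCCCCO | starting material
11 | benzyl undec-10-en-1-yl ether | C=CCCCCCCCCCOCc1ccccc1 | intermediate
12 | [11-(benzyloxy)undecyl]diethylborane | CCB(CC)CCCCCCCCCCCOCc1ccccc1 | intermediate
13 | bis[11-(benzyloxy)undecyl]zinc | c1ccccc1COCCCCCCCCCCC[Zn]CCCCCCCCCCCOCc1ccccc1 | intermediate
14 | methyl 2-[(2R)-13-(benzyloxy)-2-hydroxytridecyl]-4,6-dimethoxybenzoate | COC(=O)c1c(OC)cc(OC)cc1C[C@H](O)CCCCCCCCCCCOCc2ccccc2 | intermediate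
15 | (3R)-3-[11-(benzyloxy)undecyl]-6,8-dimethoxyisochroman-1-one | COc1cc(OC)c2c(c1)C[C@@H](CCCCCCCCCCCOCc3ccccc3)OC2=O | intermediate
16 | (3R)-8-[(dichloroboranyl)oxy]-3-{11-[(dichloroboranyl)oxy]undecyl}-6-methoxyisochroman-1-one | COc1cc(OB(Cl)Cl)c2c(c1)C[C@@H](CCCCCCCCCCCOB(Cl)Cl)OC2=O | intermediate
17 | (3R)-8-hydroxy-3-(11-hydroxyundecyl)-6-methoxyisochroman-1-one | COc1cc(O)c2c(c1)C[C@@H](CCCCCCCCCCCO)OC2=O | target

Total step count: 9. Longest linear sequence: 7 steps (steps 1, 2, 3, 4, 5, 8 and 9 from 1); the side-chain branch (steps 6 and 7) joins at step 8.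

Steps most likely to fail

Step 8. What may go wrong: poor facial selectivity in the alkyl transfer, enolisation or self-condensation of the arylacetaldehyde outrunning the addition, or ethyl transfer from residual ethylzinc species carried over from step 7. The fallback sets out from 9 and also makes 13 unnecessary. Brown allylation of 9 with (+)-Ipc2B(allyl) (from (+)-Ipc2BOMe and allylMgBr, Et2O, −78 °C; NaOH/H2O2 work-up), the antipode expected to deliver allyl to the Re face, should give methyl 2-[(2R)-2-hydroxypent-4-en-1-yl]-4,6-dimethoxybenzoate F1. F1 should lactonise during the basic work-up or with catalytic TsOH to (3R)-6,8-dimethoxy-3-(prop-2-en-1-yl)isochroman-1-one F2. Cross-metathesis of F2 with an excess of benzyl dec-9-en-1-yl ether F3 (from dec-9-en-1-ol, NaH and BnBr) and the second-generation Grubbs catalyst RuCl2(=CHPh)(H2IMes)(PCy3) in CH2Cl2 at 40 °C should give (3R)-3-[(2E)-11-(benzyloxy)undec-2-en-1-yl]-6,8-dimethoxyisochroman-1-one F4, any Z isomer being carried along. Hydrogenation of the alkene with H2 and RhCl(PPh3)3 in toluene/EtOH, which leaves the benzyl ether, brings the material back to the route at 15.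

Step 5. What may go wrong: over-oxidation of the electron-rich arene by ozone, or aldol self-condensation and air oxidation of the arylacetaldehyde during isolation. The fallback sets out from 5 and bypasses step 4 as well. Suzuki–Miyaura coupling of 5 with commercial (E)-2-(2-ethoxyvinyl)-4,4,5,5-tetramethyl-1,3,2-dioxaborolane (Pd(PPh3)4, K2CO3, dioxane/H2O, 80 °C) should give methyl 2-[(E)-2-ethoxyethenyl]-4,6-dimethoxybenzoate F5, a storable masked form of the aldehyde. Hydrolysis of the enol ether with dilute aqueous HCl in THF at 0 °C → rt, done just before the key step, returns to the route at 9.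

Step 9. What may go wrong: benzylation of the electron-rich ring by the benzyl cation, incomplete cleavage of the unactivated primary benzyl ether at temperatures that spare the C6 ether, or partial loss of the C6 methyl group if the mixture has to be warmed. The fallback sets out from 15 and separates the two cleavages into orthogonal operations. Hydrogenolysis (H2, Pd/C, EtOAc, rt) should give (3R)-3-(11-hydroxyundecyl)-6,8-dimethoxyisochroman-1-one F6 without any cationic benzyl species. Chelation-controlled mono-demethylation of F6 with BCl3 (CH2Cl2, −78 °C → 0 °C), which then has only the peri C8 ether to cleave, returns to the route at 17.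

Further compounds
F1 | step 8 | methyl 2-[(2R)-2-hydroxypent-4-en-1-yl]-4,6-dimethoxybenzoate | COC(=O)c1c(OC)cc(OC)cc1C[C@H](O)CC=C
F2 | step 8 | (3R)-6,8-dimethoxy-3-(prop-2-en-1-yl)isochroman-1-one | COc1cc(OC)c2c(c1)C[C@@H](CC=C)OC2=O
F3 | step 8 | benzyl dec-9-en-1-yl ether | C=CCCCCCCCCOCc1ccccc1
F4 | step 8 | (3R)-3-[(2E)-11-(benzyloxy)undec-2-en-1-yl]-6,8-dimethoxyisochroman-1-one | COc1cc(OC)c2c(c1)C[C@@H](C/C=C/CCCCCCCCOCc3ccccc3)OC2=O
F5 | step 5 | methyl 2-[(E)-2-ethoxyethenyl]-4,6-dimethoxybenzoate | COC(=O)c1c(OC)cc(OC)cc1/C=C/OCC
F6 | step 9 | (3R)-3-(11-hydroxyundecyl)-6,8-dimethoxyisochroman-1-one | COc1cc(OC)c2c(c1)C[C@@H](CCCCCCCCCCCO)OC2=O
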